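The route rests on cutting C8–C9, the bond between the propargylic methylene and the trans-9,10-oxirane ring (C9, C10 and the ring oxygen). That ring is read as a latent anti chlorohydrin, so one SE2′ propargylboration of (S)-2-chlorononanal, an amine-free, freshly made C9–C17 aldehyde whose C10 chloride steers attack, forms C8–C9, sets C9 and delivers the terminal C6–C7 alkyne in a single operation. Base then closes the oxirane with inversion at C10; bromination, Cadiot–Chodkiewicz union with (S)-pent-1-en-4-yn-3-ol and Steglich acylation with linoleic acid finish the (3S,9R,10R) target.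

Key step: step 2

Remarks on the chemistry (assumptions)
- The target SMILES is read as (3S,9R,10R) with a trans-oxirane.
- (2R,5R)-2,5-Diphenylpyrrolidine is assumed to be the catalyst enantiomer that gives the (S)-chloroaldehyde (chlorination of the unshielded enamine face); if a test run shows the opposite sense, its antipode is used.
- The (R)-configured phosphoric acid is assumed to be the enantiomer that prefers the Re face of the formyl group, the face also favoured by the C10 chloride.
- The lipase is assumed to acylate the (R)-carbinol (silylethynyl as large group, vinyl as medium group), so that the (S)-alcohol is the recovered one.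

Step 1
Reactants: 1 nonanal
Product: 2 (S)-2-chlorononanal
Conditions: NCS (1.3 equiv), (2R,5R)-2,5-diphenylpyrrolidine (10 mol%), CH2Cl2, 0 °C to rt; pentane, filter; cold 0.5 M HCl wash, MgSO4; concentrate cold, use at once
Reagents that add atoms: N-chlorosuccinimide, ClN1C(=O)CCC1=O
Why: Enamine-mediated organocatalytic α-chlorination, in which the C2-symmetric amine forms an E-enamine with one face screened by a phenyl group so that chlorine from NCS enters on the open face and sets C10 as S, while the acid wash removes the amine that would otherwise neutralise the phosphoric acid of step 2.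

Step 2
Reactants: 2 (S)-2-chlorononanal; 3 allenylboronic acid pinacol ester
Product: 5 (4R,5S)-5-chlorododec-1-yn-4-ol, via pinacol borate ester 4 (not isolated)
Conditions: 3 (1.5 equiv), (R)-3,3′-bis(2,4,6-triisopropylphenyl)-1,1′-binaphthyl-2,2′-diyl hydrogen phosphate ((R)-TRIP, 5 mol%), 4 Å MS, toluene, −20 to 0 °C; then H2O, rt
Reagents that add atoms: none
Why: The phosphoric acid hydrogen-bonds to a boronate oxygen while its phosphoryl oxygen holds the formyl C–H, and the terminal CH2 (γ-carbon) of the allenylboronate attacks the aldehyde carbon through a closed six-membered chair transition state (SE2′), so that C8–C9 and the B–O bond form together and borate 4, hydrolysed on work-up, carries a terminal alkyne. The closest known reaction type is the phosphoric-acid-catalysed propargylboration of aliphatic aldehydes with allenylboronic esters, taken together with anti-selective nucleophilic addition to α-chloroaldehydes. No ring is closed. The new C9 stereocentre (R) is controlled by the C10 chloride: with C–Cl held anti to C=O (Cornforth) or anti to the incoming carbon (polar Felkin–Anh) the nucleophile passes the C10 hydrogen and reaches the Re face, and the (R)-configured catalyst is chosen because it should favour the same face. The step needs anti over syn addition, propargyl over allenyl transfer and an untouched C10 centre; the α-chlorine dipole, the cyclic γ-selective transition state and the acidic, amine-free medium at low temperature should secure these in turn. The minor (R)-aldehyde meets a mismatched catalyst and should end mainly in a separable diastereomer.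

Step 3
Reactants: 5 (4R,5S)-5-chlorododec-1-yn-4-ol
Product: 6 (2R,3R)-2-heptyl-3-(prop-2-yn-1-yl)oxirane
Conditions: KOH (powdered, 2 equiv), EtOH, 0 °C to rt
Reagents that add atoms: none
Why: Intramolecular Williamson (SN2) ring closure in which the C9 alkoxide displaces chloride at C10 from the rear in a 3-exo-tet mode, so that C10 is inverted to R, C9 stays R and the anti chlorohydrin can give only the trans-oxirane, while cold ethanolic KOH should not isomerise the terminal alkyne.

Step 4
Reactants: 6 (2R,3R)-2-heptyl-3-(prop-2-yn-1-yl)oxirane
Product: 7 (2R,3R)-2-(3-bromoprop-2-yn-1-yl)-3-heptyloxirane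
Conditions: NBS (1.1 equiv), AgNO3 (10 mol%), acetone, rt, dark
Reagents that add atoms: N-bromosuccinimide, BrN1C(=O)CCC1=O
Why: Silver-catalysed electrophilic bromination of a terminal alkyne (a silver acetylide is brominated by NBS) under neutral conditions, which should leave the oxirane and both stereocentres alone.

Step 5
Reactants: 8 acrolein; 9 trimethylsilylacetylene
Product: 11 rac-5-(trimethylsilyl)pent-1-en-4-yn-3-ol, via lithium (trimethylsilyl)acetylide 10 (not isolated)
Conditions: 9, n-BuLi, THF, −78 °C; then 8, −78 °C; aq NH4Cl
Reagents that add atoms: none
Why: 1,2-Addition of a lithium acetylide to an enal at −78 °C, where the hard nucleophile attacks the carbonyl and not the β-carbon; the carbinol is made racemic on purpose because the next step resolves it.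

Step 6
Reactants: 11 rac-5-(trimethylsilyl)pent-1-en-4-yn-3-ol
Product: 12 (S)-5-(trimethylsilyl)pent-1-en-4-yn-3-ol
Conditions: Amano lipase AK, vinyl acetate, hexane, rt, run slightly beyond half conversion; chromatography (alcohol fraction)
Reagents that add atoms: none
Why: Lipase-catalysed kinetic resolution by irreversible acetyl transfer from vinyl acetate, in which the empirical size rule for secondary alcohols predicts acylation of the (R)-enantiomer (large silylethynyl, medium vinyl), so that the (S)-alcohol is recovered and its purity should rise as conversion passes one half.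

Step 7
Reactants: 12 (S)-5-(trimethylsilyl)pent-1-en-4-yn-3-ol
Product: 13 (S)-pent-1-en-4-yn-3-ol
Conditions: K2CO3 (0.2 equiv), MeOH, 0 °C to rt; Et2O/brine, cold concentration (volatile), used as Et2O solution
Reagents that add atoms: none
Why: Base-catalysed methanolysis of the alkynyl C–Si bond (protodesilylation), which does not touch the C3 carbinol centre.

Step 8
Reactants: 7 (2R,3R)-2-(3-bromoprop-2-yn-1-yl)-3-heptyloxirane; 13 (S)-pent-1-en-4-yn-3-ol
Product: 14 (3S)-8-[(2R,3R)-3-heptyloxiran-2-yl]oct-1-ene-4,6-diyn-3-ol
Conditions: 13 (1.5 equiv), CuCl (10 mol%), NH2OH·HCl, 30% aq n-BuNH2, Et2O, 0 °C; slow addition of 7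
Reagents that add atoms: none
Why: Cadiot–Chodkiewicz coupling, in which the copper acetylide of 13 couples at the C–Br carbon of 7 to give the unsymmetrical 1,3-diyne, hydroxylamine keeps copper monovalent so that oxidative homocoupling is held back, and at 0 °C the oxirane and the C3 centre should stay untouched.

Step 9
Reactants: 14 (3S)-8-[(2R,3R)-3-heptyloxiran-2-yl]oct-1-ene-4,6-diyn-3-ol; 15 linoleic acid
Product: 16 (3S)-8-[(2R,3R)-3-heptyloxiran-2-yl]oct-1-ene-4,6-diyn-3-yl (9Z,12Z)-octadeca-9,12-dienoate
Conditions: DCC (N,N′-dicyclohexylcarbodiimide, 1.2 equiv), DMAP (0.1 equiv), CH2Cl2, 0 °C to rt, argon, dark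
Reagents that add atoms: none
Why: Steglich esterification, in which DCC activates the acid as an O-acylisourea and DMAP relays the acyl group to the C3 hydroxyl, so that only the O–H bond of 14 is broken and the S configuration is kept, while the neutral medium should spare the oxirane, the diyne and the skipped Z,Z-diene.

Compound list
1 | nonanal | CCCCCCCCC=O | starting material
2 | (S)-2-chlorononanal | CCCCCCC[C@H](Cl)C=O | intermediate
3 | allenylboronic acid pinacol ester (4,4,5,5-tetramethyl-2-(propa-1,2-dien-1-yl)-1,3,2-dioxaborolane) | C=C=CB1OC(C)(C)C(C)(C)O1 | starting material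
4 | 2-{[(4R,5S)-5-chlorododec-1-yn-4-yl]oxy}-4,4,5,5-tetramethyl-1,3,2-dioxaborolane (pinacol borate ester) | C#CC[C@@H](OB1OC(C)(C)C(C)(C)O1)[C@@H](Cl)CCCCCCC | intermediate (not isolated)
5 | (4R,5S)-5-chlorododec-1-yn-4-ol | C#CC[C@@H](O)[C@@H](Cl)CCCCCCC | intermediate
6 | (2R,3R)-2-heptyl-3-(prop-2-yn-1-yl)oxirane | C#CC[C@H]1O[C@@H]1CCCCCCC | intermediate
7 | (2R,3R)-2-(3-bromoprop-2-yn-1-yl)-3-heptyloxirane | BrC#CC[C@H]1O[C@@H]1CCCCCCC | intermediate
8 | acrolein | C=CC=O | starting material
9 | trimethylsilylacetylene | C#C[Si](C)(C)C | starting material
10 | lithium (trimethylsilyl)acetylide | [Li]C#C[Si](C)(C)C | intermediate (not isolated)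
11 | rac-5-(trimethylsilyl)pent-1-en-4-yn-3-ol | C=CC(O)C#C[Si](C)(C)C | intermediate
12 | (S)-5-(trimethylsilyl)pent-1-en-4-yn-3-ol | C=C[C@@H](C#C[Si](C)(C)C)O | intermediate
13 | (S)-pent-1-en-4-yn-3-ol | C=C[C@@H](C#C)O | intermediate
14 | (3S)-8-[(2R,3R)-3-heptyloxiran-2-yl]oct-1-ene-4,6-diyn-3-ol | C=C[C@@H](C#CC#CC[C@H]1O[C@@H]1CCCCCCC)O | intermediate
15 | linoleic acid ((9Z,12Z)-octadeca-9,12-dienoic acid) | OC(=O)CCCCCCC/C=C\C/C=C\CCCCC | starting material
16 | (3S)-8-[(2R,3R)-3-heptyloxiran-2-yl]oct-1-ene-4,6-diyn-3-yl (9Z,12Z)-octadeca-9,12-dienoate | C=C[C@@H](C#CC#CC[C@H]1O[C@@H]1CCCCCCC)OC(=O)CCCCCCC/C=C\C/C=C\CCCCC | target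

Total step count: 9. Longest linear sequence: 6 steps (steps 1, 2, 3, 4, 8 and 9); the three-step branch (steps 5 to 7) joins at step 8.

Steps most likely to fail

Step 2. Facial selectivity may be poor if the catalyst and the C10 chloride prefer opposite faces, C10 may epimerise through enolisation before addition, and allenyl transfer may compete with propargyl transfer. The fallback drops boron and catalyst control and relies on substrate control alone. It sets out from 2, which is added at −78 °C in THF to 3-lithio-1-(trimethylsilyl)propyne (from 1-(trimethylsilyl)propyne and n-BuLi). Organolithium addition to α-chloroaldehydes is anti-selective, so this should give (4R,5S)-5-chloro-1-(trimethylsilyl)dodec-1-yn-4-ol F1, with any allenic regioisomer removed by chromatography. KOH in MeOH then closes the oxirane and cleaves the C–Si bond in the same flask, and the route is rejoined at 6.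

Step 8. The volatile, water-soluble alkynol may be lost on isolation, oxidative homocoupling may consume it, and the amine may slowly open the oxirane during a sluggish coupling. The fallback reverses the roles of the partners and so avoids steps 4 and 7. It sets out from 12, which NBS and AgNO3 (10 mol%) in acetone should convert directly, by bromodesilylation, into (S)-5-bromopent-1-en-4-yn-3-ol F2. F2 is added slowly to the non-volatile terminal alkyne 6 (used in excess and recoverable) with CuCl, NH2OH·HCl and aqueous n-BuNH2 at 0 °C, and the route is rejoined at 14.

Step 1. The chloroaldehyde may lose configuration at C10 by enolisation while the amine catalyst is removed, or residual amine may be carried over and neutralise the phosphoric acid. The fallback stores the stereocentre in a stable form. It sets out from 1: the chlorination mixture is quenched in the flask with NaBH4 in MeOH at 0 °C to give (S)-2-chlorononan-1-ol F3, which can be chromatographed, assayed for enantiomeric purity and kept. Oxidation with Dess–Martin periodinane (NaHCO3, CH2Cl2, 0 °C) shortly before use then returns amine-free material at 2.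

Further compounds
F1 | step 2 | (4R,5S)-5-chloro-1-(trimethylsilyl)dodec-1-yn-4-ol | C[Si](C)(C)C#CC[C@@H](O)[C@@H](Cl)CCCCCCC
F2 | step 8 | (S)-5-bromopent-1-en-4-yn-3-ol | C=C[C@@H](C#CBr)O
F3 | step 1 | (S)-2-chlorononan-1-ol | CCCCCCC[C@H](Cl)CO
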